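**Retrosynthetic overview** (ring A = formyl-bearing benzene, carrying in order round the ring the ester carbonyl carbon, the ether oxygen, CHO, OH, H and CH3; ring B = hexasubstituted benzene, B1 ester O, B2 CH2OH, B3 OH, B4 lactone C=O, B5 lactol carbon, B6 ether O; ring C = seven-membered lactone; ring D = lactol)
1. Ring D (lactone carbonyl on B4, lactol carbon on B5) is an isocoumarin lactone lacking its C3, so it is made last: the B4–C(=O)–O–CH=CH–B5 enol-ester alkene is cleaved with ozone, C3 leaves as formate and the B4 acid closes onto the new B5 aldehyde. This rests on the B5 methyl and B4 ester of an orsellinate being neighbours that can be annulated to that isocoumarin.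
2. Ring C is closed before that by lactonization of the ring A carboxylic acid with B1–OH, after the diaryl ether is made by SNAr of the B6 phenoxide on a ring A fluoride flanked by the formyl and ester groups (electron-rich nucleophile, electron-poor electrophile; B1–O blocked as allyl ether).
3. Ring B comes from methyl orsellinate: C3 formylation (becomes B2–CH2OH, tied to B3–OH as an isopropylidene acetal), C5 bromination then hydroxylation (B6–OH), and lateral lithiation/methyl formate at the B5 methyl to give the isocoumarin.
4. Ring A comes from 3-fluoro-5-methylphenol: para bromination, MOM ether, Br–Li exchange/allyl chloroformate, then ortho-magnesiation/formylation between F and OMOM.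
5. Order of ring formation: 1,3-dioxine (protecting ring), isocoumarin pyranone, ring C, ring D; the lactol stereocentre is fixed last by seeded crystallization.

Key step: step 16

Assumption: the lactol carbon epimerizes in solution by ring–chain tautomerism, so the single (S) enantiomer can only be delivered as a crystalline solid; it is assumed that the target crystallizes as a conglomerate and that seed crystals of the wanted enantiomorph are available from a small sample resolved on a chiral stationary phase.

**Route**

Step 1
Reactants: 1 methyl orsellinate
Product: 2 methyl haematommate (methyl 3-formyl-2,4-dihydroxy-6-methylbenzoate)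
Conditions: Cl2CHOMe, TiCl4, CH2Cl2, 0 °C; aq HCl
Reagents that add atoms: dichloromethyl methyl ether, COC(Cl)Cl; water, O
Why: Rieche formylation, in which the titanium phenoxide delivers the electrophile ortho and C3 between the two hydroxyls is the most activated ring position, so 2 should be the main product and the minor 5-formyl isomer is removed by crystallization.

Step 2
Reactants: 2 methyl haematommate
Product: 3 methyl 4-(allyloxy)-3-formyl-2-hydroxy-6-methylbenzoate
Conditions: allyl bromide (1.05 equiv), K2CO3, acetone, rt
Reagents that add atoms: allyl bromide, C=CCBr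
Why: Williamson etherification, selective for the 4-OH (para to the ester, the more acidic and more exposed phenol) because the 2-OH is wedged between the formyl and ester groups and locked in its hydrogen bond to the ester carbonyl.

Step 3
Reactants: 3 methyl 4-(allyloxy)-3-formyl-2-hydroxy-6-methylbenzoate
Product: 4 methyl 4-(allyloxy)-5-bromo-3-formyl-2-hydroxy-6-methylbenzoate
Conditions: NBS, DMF, 0 °C, dark
Reagents that add atoms: N-bromosuccinimide, O=C1CCC(=O)N1Br
Why: Electrophilic aromatic bromination at C5, the only free ring position, which is activated by the para 2-OH and the ortho allyloxy group, while the allyl double bond should be left untouched under these ionic, water-free conditions.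

Step 4
Reactants: 4 methyl 4-(allyloxy)-5-bromo-3-formyl-2-hydroxy-6-methylbenzoate
Product: 5 methyl 4-(allyloxy)-5-bromo-2-hydroxy-3-(hydroxymethyl)-6-methylbenzoate
Conditions: NaBH4, THF/MeOH, 0 °C
Reagents that add atoms: none
Why: Borohydride reduction, in which the aldehyde reacts far faster than the hindered, hydrogen-bonded aryl ester.

Step 5
Reactants: 5 methyl 4-(allyloxy)-5-bromo-2-hydroxy-3-(hydroxymethyl)-6-methylbenzoate
Product: 6 methyl 5-(allyloxy)-6-bromo-2,2,7-trimethyl-4H-1,3-benzodioxine-8-carboxylate
Conditions: 2,2-dimethoxypropane, PPTS (cat.), acetone, rt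
Reagents that add atoms: 2,2-dimethoxypropane, COC(C)(C)OC
Why: Acid-catalysed transacetalization (isopropylidene acetal formation) of the only 1,3-related hydroxyl pair, which masks the future B2–CH2OH and B3–OH in one six-membered 1,3-dioxine.

Step 6
Reactants: 6 methyl 5-(allyloxy)-6-bromo-2,2,7-trimethyl-4H-1,3-benzodioxine-8-carboxylate
Product: 8 methyl 5-(allyloxy)-6-hydroxy-2,2,7-trimethyl-4H-1,3-benzodioxine-8-carboxylate, via lithium aryltriisopropoxyborate 7 (not isolated)
Conditions: B(Oi-Pr)3, n-BuLi, THF/PhMe, −90 °C (in situ quench); then H2O2, aq NaOH, 0 °C
Reagents that add atoms: hydrogen peroxide, OO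
Why: Bromine–lithium exchange with in situ borate trapping followed by oxidation of the arylboron ate complex (1,2-aryl shift from boron to oxygen), the exchange being faster than attack on the doubly ortho-substituted ester and the aryllithium being captured by the borate as it forms.

Step 7
Reactants: 8 methyl 5-(allyloxy)-6-hydroxy-2,2,7-trimethyl-4H-1,3-benzodioxine-8-carboxylate
Product: 9 methyl 5-(allyloxy)-6-(1-ethoxyethoxy)-2,2,7-trimethyl-4H-1,3-benzodioxine-8-carboxylate (racemic at the acetal carbon)
Conditions: ethyl vinyl ether, PPTS (cat.), CH2Cl2, rt
Reagents that add atoms: ethyl vinyl ether, C=COCC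
Why: Acid-catalysed addition of the phenol to the enol ether gives a base-stable 1-ethoxyethyl acetal that shields the acidic OH during the lithiation, the new acetal carbon being racemic and lost again in step 8.

Step 8
Reactants: 9 methyl 5-(allyloxy)-6-(1-ethoxyethoxy)-2,2,7-trimethyl-4H-1,3-benzodioxine-8-carboxylate
Product: 12 ring B isocoumarin phenol (6-(allyloxy)-5-hydroxyisocoumarin whose 8-O and 7-CH2O are bridged by an isopropylidene acetal), via benzylic lithium 10 (not isolated), via arylacetaldehyde 11 (not isolated)
Conditions: LiN(i-Pr)2 (2.2 equiv), THF, −78 °C; HCO2Me (excess), −78 °C; AcOH, −78 °C → rt; then PPTS, MeOH (3 equiv), PhMe, 70 °C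
Reagents that add atoms: methyl formate, COC=O
Why: Lateral lithiation of the ortho-toluate and Claisen-type formylation give the arylacetaldehyde, which under mild acid undergoes enol lactonization to the isocoumarin with loss of methanol while the labile 1-ethoxyethyl acetal is exchanged off by methanol and the cyclic isopropylidene acetal persists.

Step 9
Reactants: 13 3-fluoro-5-methylphenol
Product: 14 4-bromo-3-fluoro-5-methylphenol
Conditions: NBS, MeCN, 0 °C
Reagents that add atoms: N-bromosuccinimide, O=C1CCC(=O)N1Br
Why: Electrophilic bromination of a 3,5-disubstituted phenol, which is expected to go para to the hydroxyl and so places bromine between fluorine and methyl.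

Step 10
Reactants: 14 4-bromo-3-fluoro-5-methylphenol
Product: 15 2-bromo-1-fluoro-5-(methoxymethoxy)-3-methylbenzene
Conditions: MOMCl, i-Pr2NEt, CH2Cl2, 0 °C → rt
Reagents that add atoms: chloromethyl methyl ether, COCCl
Why: O-alkylation of the phenol with the chloromethyl ether (acetal-type protection) under amine base.

Step 11
Reactants: 15 2-bromo-1-fluoro-5-(methoxymethoxy)-3-methylbenzene
Product: 17 allyl 2-fluoro-4-(methoxymethoxy)-6-methylbenzoate, via aryllithium 16 (not isolated)
Conditions: n-BuLi, THF, −78 °C; then cannulated into allyl chloroformate, THF, −78 °C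
Reagents that add atoms: allyl chloroformate, C=CCOC(Cl)=O
Why: Bromine–lithium exchange at −78 °C (faster than ortho-deprotonation and below the temperature at which the ortho-fluoroaryllithium loses LiF) followed by acylation with the chloroformate under inverse addition, the doubly ortho-substituted ester resisting a second addition.

Step 12
Reactants: 17 allyl 2-fluoro-4-(methoxymethoxy)-6-methylbenzoate
Product: 19 allyl 2-fluoro-3-formyl-4-(methoxymethoxy)-6-methylbenzoate, via arylmagnesium chloride 18 (not isolated)
Conditions: TMPMgCl·LiCl, THF, −20 → 0 °C; DMF; aq NH4Cl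
Reagents that add atoms: N,N-dimethylformamide, CN(C)C=O
Why: Directed ortho-magnesiation at the C–H between fluorine and the methoxymethoxy group (the most acidic ring position, to which both groups direct the hindered amide base), with the ester tolerated by the magnesium amide, followed by Bouveault-type formylation of the aryl Grignard with DMF.

Step 13
Reactants: 12 ring B isocoumarin phenol; 19 allyl 2-fluoro-3-formyl-4-(methoxymethoxy)-6-methylbenzoate
Product: 20 diaryl ether (B6–O–ring A ether; ring A as allyl ester, B1 as allyl ether)
Conditions: Cs2CO3, DMSO, 60 °C, degassed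
Reagents that add atoms: none
Why: Nucleophilic aromatic substitution (addition–elimination) in which the ring A fluoride is activated by the ortho formyl and ortho ester groups that stabilize the Meisenheimer adduct, and the electron-rich B6 phenoxide is the only free nucleophile because B1–O is allylated.

Step 14
Reactants: 20 diaryl ether
Product: 21 seco acid (free ring A CO2H and free B1–OH)
Conditions: Pd(PPh3)4 (5 mol %), N-methylaniline, THF, rt
Reagents that add atoms: none
Why: Tsuji–Trost deallylation in which zerovalent palladium ionizes both the allyl ester and the allyl aryl ether to π-allyl complexes that are captured by the weakly nucleophilic amine, leaving the acetals, the aldehyde and the enol lactone untouched.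

Step 15
Reactants: 21 seco acid
Product: 22 isocoumarin-fused depsidone (key-step precursor; ring A OH as MOM ether, B2–CH2O and B3–O as isopropylidene acetal)
Conditions: EDC·HCl, DMAP, CH2Cl2 (0.005 M), rt
Reagents that add atoms: none
Why: Carbodiimide lactonization (Steglich-type esterification) at high dilution, the activated ring A acyl group being held next to the B1 phenol by the diaryl ether so that the seven-membered ring C closes.

Step 16
Reactants: 22 isocoumarin-fused depsidone
Product: 25 protected salazinic acid lactol (racemic, interconverting pair; target-configured enantiomer drawn), via ozonide 23 (not isolated), via formic anhydride aldehyde 24 (not isolated)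
Conditions: O3, CH2Cl2, −78 °C (Sudan Red 7B end point); Me2S, −78 °C → rt; then THF/pH 7 phosphate buffer, rt
Reagents that add atoms: ozone, [O-][O+]=O
Why: Ozone adds as a 1,3-dipole to the C3=C4 enol-ester alkene, the primary ozonide fragments and recloses to ozonide 23, Me2S reduces it to the B5 aldehyde and the mixed formic anhydride on B4 (24), and water then attacks the formyl carbon so that C3 leaves as formic acid. The closest known reaction type is the ozonolysis of isocoumarins and related enol lactones to 2-formylbenzoic acids, which exist as 3-hydroxyphthalides. Ring D closes by 5-exo-trig addition of the B4 carboxylic acid oxygen to the B5 aldehyde, which forms the lactone oxygen to lactol carbon bond. The lactol carbon is the only new stereocentre and nothing controls it here: it forms as a racemic pair that interconverts through the open aldehyde acid, and its configuration is fixed only in step 18. The step needs chemoselectivity for the alkene over two arenes, an aryl aldehyde and the acetal C–H bonds; this is secured because the enol-ester alkene is the only non-aromatic C=C and the most electron-rich π bond, both rings carry acyl groups and only acylated, arylated or acetal-bound oxygens, and ozone is dosed at −78 °C to a dye end point.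

Step 17
Reactants: 25 protected salazinic acid lactol
Product: 26 racemic salazinic acid
Conditions: aq HCl (3 M)/THF, 45 °C
Reagents that add atoms: none
Why: Acid hydrolysis of the methoxymethyl and isopropylidene acetals in an aqueous medium, which returns any benzylic cation at B2 to the alcohol and leaves aryl ester, aldehyde and lactol intact, the lactol carbon remaining an equilibrating pair.

Step 18
Reactants: 26 racemic salazinic acid
Product: 27 salazinic acid, (S)-lactol enantiomer (CNP0166154.1), as crystalline solid
Conditions: seed crystals of 27, acetone/H2O slurry, Et3N/AcOH (cat.), glass-bead attrition with temperature cycling 20–40 °C; filtered cold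
Reagents that add atoms: none
Why: Proposed new method: the lactol racemizes in solution through the achiral ring-opened 2-formylbenzoic acid, so in a seeded, ground slurry the solution should feed only the seeded enantiomorph until the whole solid is homochiral, provided the compound forms a conglomerate; the closest known reaction type is the seeded crystallization-induced asymmetric transformation (attrition-enhanced deracemization) of conglomerates that racemize in solution.

**Compound list**
1 | methyl orsellinate (methyl 2,4-dihydroxy-6-methylbenzoate) | COC(=O)c1c(C)cc(O)cc1O | starting material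
2 | methyl haematommate (methyl 3-formyl-2,4-dihydroxy-6-methylbenzoate) | COC(=O)c1c(C)cc(O)c(C=O)c1O | intermediate
3 | methyl 4-(allyloxy)-3-formyl-2-hydroxy-6-methylbenzoate | COC(=O)c1c(C)cc(OCC=C)c(C=O)c1O | intermediate
4 | methyl 4-(allyloxy)-5-bromo-3-formyl-2-hydroxy-6-methylbenzoate | COC(=O)c1c(C)c(Br)c(OCC=C)c(C=O)c1O | intermediate
5 | methyl 4-(allyloxy)-5-bromo-2-hydroxy-3-(hydroxymethyl)-6-methylbenzoate | COC(=O)c1c(C)c(Br)c(OCC=C)c(CO)c1O | intermediate
6 | methyl 5-(allyloxy)-6-bromo-2,2,7-trimethyl-4H-1,3-benzodioxine-8-carboxylate | COC(=O)c1c(C)c(Br)c(OCC=C)c2COC(C)(C)Oc12 | intermediate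
7 | lithium aryltriisopropoxyborate from 6 (boron at C6 of the benzodioxine) | COC(=O)c1c(C)c([B-](OC(C)C)(OC(C)C)OC(C)C)c(OCC=C)c2COC(C)(C)Oc12.[Li+] | intermediate
8 | methyl 5-(allyloxy)-6-hydroxy-2,2,7-trimethyl-4H-1,3-benzodioxine-8-carboxylate | COC(=O)c1c(C)c(O)c(OCC=C)c2COC(C)(C)Oc12 | intermediate
9 | methyl 5-(allyloxy)-6-(1-ethoxyethoxy)-2,2,7-trimethyl-4H-1,3-benzodioxine-8-carboxylate (racemic) | COC(=O)c1c(C)c(OC(C)OCC)c(OCC=C)c2COC(C)(C)Oc12 | intermediate
10 | benzylic lithium of 9 (7-lithiomethyl) | COC(=O)c1c(C[Li])c(OC(C)OCC)c(OCC=C)c2COC(C)(C)Oc12 | intermediate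
11 | methyl 5-(allyloxy)-6-(1-ethoxyethoxy)-2,2-dimethyl-7-(2-oxoethyl)-4H-1,3-benzodioxine-8-carboxylate (racemic) | COC(=O)c1c(CC=O)c(OC(C)OCC)c(OCC=C)c2COC(C)(C)Oc12 | intermediate
12 | ring B isocoumarin phenol: 6-(allyloxy)-5-hydroxyisocoumarin with isopropylidene acetal bridging 8-O and 7-CH2O | O=C1OC=Cc2c(O)c(OCC=C)c3COC(C)(C)Oc3c12 | intermediate
13 | 3-fluoro-5-methylphenol | Cc1cc(O)cc(F)c1 | starting material
14 | 4-bromo-3-fluoro-5-methylphenol | Cc1cc(O)cc(F)c1Br | intermediate
15 | 2-bromo-1-fluoro-5-(methoxymethoxy)-3-methylbenzene | COCOc1cc(C)c(Br)c(F)c1 | intermediate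
16 | [2-fluoro-4-(methoxymethoxy)-6-methylphenyl]lithium | COCOc1cc(C)c([Li])c(F)c1 | intermediate
17 | allyl 2-fluoro-4-(methoxymethoxy)-6-methylbenzoate | C=CCOC(=O)c1c(C)cc(OCOC)cc1F | intermediate
18 | arylmagnesium chloride of 17 (magnesium at C3, between F and OMOM) | C=CCOC(=O)c1c(C)cc(OCOC)c([Mg]Cl)c1F | intermediate
19 | allyl 2-fluoro-3-formyl-4-(methoxymethoxy)-6-methylbenzoate | C=CCOC(=O)c1c(C)cc(OCOC)c(C=O)c1F | intermediate
20 | diaryl ether: allyl 3-formyl-4-(methoxymethoxy)-6-methylbenzoate carrying at C2 the 5-oxy group of isocoumarin 12 (B1 O-allyl) | C=CCOC(=O)c1c(C)cc(OCOC)c(C=O)c1Oc1c(OCC=C)c2COC(C)(C)Oc2c2c1C=COC2=O | intermediate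
21 | seco acid: 2-aryloxy-3-formyl-4-(methoxymethoxy)-6-methylbenzoic acid with free B1 phenol | OC(=O)c1c(C)cc(OCOC)c(C=O)c1Oc1c(O)c2COC(C)(C)Oc2c2c1C=COC2=O | intermediate
22 | isocoumarin-fused depsidone (ring A O-MOM; B2–CH2O/B3–O isopropylidene acetal) | Cc1cc(OCOC)c(C=O)c2c1C(=O)Oc1c3COC(C)(C)Oc3c3c(c1O2)C=COC3=O | intermediate
23 | ozonide of 22 (1,2,4-trioxolane across former C3/C4; racemic, bridgeheads cis) | Cc1cc(OCOC)c(C=O)c2c1C(=O)Oc1c3COC(C)(C)Oc3c3c(c1O2)C4OOC(O4)OC3=O | intermediate
24 | formic anhydride aldehyde (B5–CHO, B4–C(=O)–O–CHO) | Cc1cc(OCOC)c(C=O)c2c1C(=O)Oc1c3COC(C)(C)Oc3c(C(=O)OC=O)c(C=O)c1O2 | intermediate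
25 | protected salazinic acid lactol (racemic, interconverting; target-configured enantiomer drawn) | Cc1cc(OCOC)c(C=O)c2c1C(=O)Oc1c3COC(C)(C)Oc3c3c(c1O2)[C@@H](O)OC3=O | intermediate
26 | racemic salazinic acid | Cc1cc(O)c(C=O)c2c1C(=O)Oc1c(CO)c(O)c3c(c1O2)C(O)OC3=O | intermediate
27 | salazinic acid, (S)-lactol enantiomer (CNP0166154.1) | Cc1cc(O)c(C=O)c2c1C(=O)Oc1c(CO)c(O)c3c(c1O2)[C@@H](O)OC3=O | target

**Totals**
Total step count: 18. Longest linear sequence: 14 (steps 1–8, then 13–18); ring A (steps 9–12) is made in parallel.

**Steps most likely to fail**

Step 18 (proposed new method). The solid may crystallize as a racemic compound instead of a conglomerate, or epimerization in the slurry may be too slow, so that seeding gives no enrichment. Fallback: setting out from 26, the enantiomers would be separated by preparative chromatography on a chiral stationary phase (cellulose tris(3,5-dimethylphenylcarbamate)) with an acidified, non-protic eluent at about 5 °C, where ring opening is slow. The fraction of the (S) enantiomer would be concentrated cold and crystallized at once to give 27, where the route is rejoined. The other fraction would be re-equilibrated by warming and resolved again. This fallback makes no new compound (F0).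

Step 16 (key step). Ozone may over-oxidize the alkoxy-substituted arenes or the aryl aldehyde, or oxidize the methoxymethyl acetal C–H bonds, before the alkene is consumed. Fallback: setting out from 22, catalytic OsO4 with N-methylmorpholine N-oxide in acetone/H2O would dihydroxylate only the enol-ester alkene to the racemic cis-3,4-diol F1. NaIO4 in THF/H2O would then cleave the glycol to the same formic anhydride aldehyde 24, which hydrolyses and closes to 25, where the route is rejoined.

Step 8. The formylated product may transfer a proton to unreacted benzylic anion 10 or take up a second benzylic anion, so that conversion stalls or a carbinol forms. Fallback: setting out from 9, the lithiated species 10 (LiN(i-Pr)2, THF, −78 °C) would be quenched with dimethyl carbonate to give the homophthalate diester F2, a standard trapping of lithiated toluates. i-Bu2AlH (1 equiv, PhMe, −78 °C) would reduce the unhindered aliphatic ester to aldehyde 11 while the doubly ortho-substituted aryl ester stays. The acid treatment of step 8 then gives 12, where the route is rejoined.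

**Further compounds**
F0 | step 18 | none | none
F1 | step 16 | racemic cis-3,4-dihydroxy-3,4-dihydroisocoumarin-fused depsidone (cis-diol of 22; one enantiomer drawn) | Cc1cc(OCOC)c(C=O)c2c1C(=O)Oc1c3COC(C)(C)Oc3c3c(c1O2)[C@@H](O)[C@@H](O)OC3=O
F2 | step 8 | methyl 5-(allyloxy)-6-(1-ethoxyethoxy)-7-(2-methoxy-2-oxoethyl)-2,2-dimethyl-4H-1,3-benzodioxine-8-carboxylate (racemic) | COC(=O)Cc1c(OC(C)OCC)c(OCC=C)c2COC(C)(C)Oc2c1C(=O)OC
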